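1. Feature used: in briarane numbering the cyclohexene (C1, C10–C14) and the ten-membered ring (C1–C10) share the bond C1–C10. The oxygen on C2 and the oxygenated carbon C9 sit on opposite faces at its two ends, so a C2–O–C9(=O) ester can tether a C12=C13–C14=C1 diene to a C10=C11 dienophile.
2. Ring order: first the cyclohexene together with a temporary trans-fused γ-lactone (C1, C2, O, C9, C10) by intramolecular Diels–Alder reaction of a (Z)-crotonate. Then the γ-lactone (O, C7, C8, C17, C19), after a C8 vinyllithium (C5–C8, C16–C19) opens the temporary lactone at C9. The ten-membered ring is closed last at C4–C5 by Stille coupling.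
3. Other disconnections: C13–C14 (Suzuki coupling), C7/C8 diol (hydroxyl-directed dihydroxylation), C6–Cl (SN2 with inversion after ring closure), C12 propionate last.
4. Stereochemical sources: C2 and C6 from ynone reductions, C17 from the (S)-Roche ester, C9 by Felkin–Anh reduction, C1/C10/C11/C12 from the cycloaddition.

Key step: step 12

Remark: atoms are numbered as in briaranes (C1–C20); ketone 36 is drawn open-chain although it may rest partly as its cyclic hemiketal, which reduces through the same ketone.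

Step 1
Reactants: 1 prop-2-yn-1-ol
Product: 3 (E)-3-iodo-2-methylprop-2-en-1-ol, via alkenylalane 2 (not isolated)
Conditions: Me3Al, Cp2ZrCl2 (cat.), CH2Cl2, 0 °C→rt; I2, THF, −30 °C; aq. K2CO3
Reagents that add atoms: trimethylaluminium C[Al](C)C; iodine II
Why: Zirconium-catalysed carboalumination (Negishi) adds methyl and aluminium syn across the alkyne with aluminium at the terminal carbon, and iodinolysis with retention should give the E iodide.

Step 2
Reactants: 3 (E)-3-iodo-2-methylprop-2-en-1-ol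
Product: 4 (E)-3-iodo-2-methylprop-2-enal
Conditions: MnO2, CH2Cl2, rt
Reagents that add atoms: none
Why: MnO2 oxidation of an allylic alcohol should stop at the enal and leave the vinyl iodide and the alkene geometry untouched.

Step 3
Reactants: 4 (E)-3-iodo-2-methylprop-2-enal; 5 (triisopropylsilyl)acetylene
Product: 7 rac-(E)-1-iodo-2-methyl-5-(triisopropylsilyl)pent-1-en-4-yn-3-ol, via lithium acetylide 6 (not isolated)
Conditions: n-BuLi, THF, −78 °C; then 4; H2O
Reagents that add atoms: none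
Why: 1,2-Addition of the lithium acetylide to the enal forms the C2–C3 bond; the new centre is racemic and is erased in step 4.

Step 4
Reactants: 7 rac-(E)-1-iodo-2-methyl-5-(triisopropylsilyl)pent-1-en-4-yn-3-ol
Product: 8 (E)-1-iodo-2-methyl-5-(triisopropylsilyl)pent-1-en-4-yn-3-one
Conditions: MnO2, CH2Cl2, rt
Reagents that add atoms: none
Why: MnO2 oxidises the doubly activated (allylic and propargylic) alcohol to the cross-conjugated ynone.

Step 5
Reactants: 8 (E)-1-iodo-2-methyl-5-(triisopropylsilyl)pent-1-en-4-yn-3-one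
Product: 9 (S,E)-1-iodo-2-methyl-5-(triisopropylsilyl)pent-1-en-4-yn-3-ol
Conditions: (R)-Alpine-Borane (neat), rt; MeCHO; ethanolamine
Reagents that add atoms: none
Why: Midland reduction, in which hydride is transferred from the isopinocampheyl group in a boat-like transition state with the slim alkynyl group in the hindered position, should give the (S)-carbinol (C2 of the target) from the reagent made from (+)-α-pinene.

Step 6
Reactants: 10 4-methoxybenzyl alcohol
Product: 11 (E)-1,2-dichlorovinyl 4-methoxybenzyl ether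
Conditions: KH, THF, 0 °C; trichloroethylene, −50 °C→rt
Reagents that add atoms: trichloroethylene ClC=C(Cl)Cl
Why: Alkoxide addition to dichloroacetylene generated in situ from trichloroethylene is the standard entry to 1,2-dichlorovinyl ethers.

Step 7
Reactants: 11 (E)-1,2-dichlorovinyl 4-methoxybenzyl ether
Product: 13 ethynyl 4-methoxybenzyl ether, via lithium alkoxyacetylide 12 (not isolated)
Conditions: n-BuLi (2.2 equiv), THF, −78→−40 °C; MeOH, −78 °C; cold work-up, used at once
Reagents that add atoms: none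
Why: Dehydrochlorination followed by chlorine–lithium exchange (dichlorovinyl ether route to alkynyl ethers) gives the lithium alkoxyacetylide, which is protonated cold because benzylic alkynyl ethers rearrange on warming.

Step 8
Reactants: 13 ethynyl 4-methoxybenzyl ether
Product: 14 (E)-2-{2-[(4-methoxybenzyl)oxy]vinyl}-4,4,5,5-tetramethyl-1,3,2-dioxaborolane
Conditions: pinacolborane, Cp2Zr(H)Cl (cat.), CH2Cl2, 0 °C→rt
Reagents that add atoms: pinacolborane CC1(C)OBOC1(C)C
Why: Zirconium-catalysed hydroboration of the terminal alkynyl ether is a syn addition with boron at the terminal carbon and should give the E boronate, as with ethoxyethyne.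

Step 9
Reactants: 9 (S,E)-1-iodo-2-methyl-5-(triisopropylsilyl)pent-1-en-4-yn-3-ol; 14 (E)-2-{2-[(4-methoxybenzyl)oxy]vinyl}-4,4,5,5-tetramethyl-1,3,2-dioxaborolane
Product: 15 (3R,4E,6E)-7-[(4-methoxybenzyl)oxy]-4-methyl-1-(triisopropylsilyl)hepta-4,6-dien-1-yn-3-ol
Conditions: Pd(dppf)Cl2 (cat.), aq. K3PO4, THF, rt; chromatography on Et3N-treated silica
Reagents that add atoms: none
Why: Suzuki–Miyaura coupling joins C13 to C14 with retention of both alkene geometries and tolerates the free propargylic alcohol.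

Step 10
Reactants: 15 (3R,4E,6E)-7-[(4-methoxybenzyl)oxy]-4-methyl-1-(triisopropylsilyl)hepta-4,6-dien-1-yn-3-ol; 16 but-2-ynoic acid
Product: 17 but-2-ynoate ester of 15
Conditions: DCC, DMAP (cat.), CH2Cl2, −20→0 °C
Reagents that add atoms: none
Why: Steglich esterification under neutral conditions suits the acid-labile alkoxydienyl carbinol, and the alkynoic acid cannot undergo the Z to E or deconjugative isomerisation that threatens a (Z)-enoic acid.

Step 11
Reactants: 17 but-2-ynoate ester of 15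
Product: 18 (3R,4E,6E)-7-[(4-methoxybenzyl)oxy]-4-methyl-1-(triisopropylsilyl)hepta-4,6-dien-1-yn-3-yl (Z)-but-2-enoate
Conditions: H2 (1 atm), Lindlar catalyst, quinoline, EtOAc, rt, stopped after one equivalent
Reagents that add atoms: none
Why: Lindlar semihydrogenation is a syn addition to the unhindered conjugated alkyne and should give the Z crotonate, while the TIPS-capped alkyne is too hindered to react before uptake is stopped.

Step 12
Reactants: 18 (3R,4E,6E)-7-[(4-methoxybenzyl)oxy]-4-methyl-1-(triisopropylsilyl)hepta-4,6-dien-1-yn-3-yl (Z)-but-2-enoate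
Product: 19 (3R,3aS,6R,7R,7aS)-6-[(4-methoxybenzyl)oxy]-3a,7-dimethyl-3-[(triisopropylsilyl)ethynyl]-3a,6,7,7a-tetrahydroisobenzofuran-1(3H)-one
Conditions: PhMe (5 mM), BHT, 2,6-di-tert-butyl-4-methylpyridine (cat.), sealed silylated tube, 160 °C
Reagents that add atoms: none
Why: On heating, the s-cis ester conformer places C10=C11 under the C1=C14–C13=C12 diene and a concerted, asynchronous, suprafacial [4+2] cycloaddition forms C1–C10 and C11–C12; the closest known reaction type is the thermal intramolecular Diels–Alder reaction of 2,4-pentadienyl acrylates (ester-linked 1,3,8-nonatrienes) to bicyclic γ-lactones. The cyclohexene (C1, C10–C14) closes by the [4+2] annulation itself, and the γ-lactone (C1, C2, O, C9, C10) closes in the fused mode because the three-atom tether C2–O–C9 joins the diene terminus C1 to the dienophile carbon C10, which also overrides the electronic preference of the 1-alkoxydiene. C12 follows from the E enol ether (the outside OPMB ends cis to C2), C11 from the Z crotonate (C20 cis to C9), the trans C1/C10 fusion from the transition state with the tether carbonyl and C20 exo, and C1 from C2, whose alkynyl group lies next to H14 while its hydrogen faces the inside C15 methyl, so that the tether reaches one diene face only. The step needs exo (trans-fusion) selectivity and π-face selectivity: the Z methyl should secure the first, because in the endo mode it would sit under C13/C14 and eclipse the outside OPMB group, and the C2 stereocentre should secure the second. The inside methyl and the Z methyl slow the reaction, which the intramolecular setting offsets; dilution, a non-polar solvent, a radical inhibitor and a hindered base should suppress polymerisation and ionisation of the allylic-propargylic ester.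

Step 13
Reactants: 20 methyl (S)-3-hydroxy-2-methylpropanoate
Product: 21 methyl (S)-3-[(tert-butyldimethylsilyl)oxy]-2-methylpropanoate
Conditions: TBSCl, imidazole, CH2Cl2, rt
Reagents that add atoms: tert-butyldimethylsilyl chloride CC(C)(C)[Si](C)(C)Cl
Why: Standard silylation of the primary alcohol; the stereocentre (C17 of the target) is not involved.

Step 14
Reactants: 21 methyl (S)-3-[(tert-butyldimethylsilyl)oxy]-2-methylpropanoate
Product: 22 (S)-3-[(tert-butyldimethylsilyl)oxy]-2-methylpropanal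
Conditions: DIBAL-H, CH2Cl2, −78 °C; Rochelle salt
Reagents that add atoms: none
Why: DIBAL-H at −78 °C gives a stable aluminium hemiacetal that releases the aldehyde on work-up without touching the α-stereocentre.

Step 15
Reactants: 22 (S)-3-[(tert-butyldimethylsilyl)oxy]-2-methylpropanal
Product: 23 (R)-tert-butyl[(4,4-dibromo-2-methylbut-3-en-1-yl)oxy]dimethylsilane
Conditions: CBr4, PPh3, Zn, CH2Cl2, rt
Reagents that add atoms: carbon tetrabromide BrC(Br)(Br)Br
Why: Corey–Fuchs dibromoolefination (Wittig reaction of the dibromomethylene ylide made in situ) is non-basic, so C17 is not epimerised.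

Step 16
Reactants: 23 (R)-tert-butyl[(4,4-dibromo-2-methylbut-3-en-1-yl)oxy]dimethylsilane
Product: 25 (R)-5-[(tert-butyldimethylsilyl)oxy]-4-methylpent-2-yn-1-ol, via lithium acetylide 24 (not isolated)
Conditions: n-BuLi (2.1 equiv), THF, −78 °C; (CH2O)n, −78 °C→rt; H2O
Reagents that add atoms: formaldehyde (as paraformaldehyde) C=O
Why: Second stage of the Corey–Fuchs sequence: bromine–lithium exchange, 1,2-shift and deprotonation give the lithium acetylide, which is hydroxymethylated by formaldehyde (C6).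

Step 17
Reactants: 25 (R)-5-[(tert-butyldimethylsilyl)oxy]-4-methylpent-2-yn-1-ol
Product: 27 (S,Z)-5-[(tert-butyldimethylsilyl)oxy]-3-iodo-4-methylpent-2-en-1-ol, via cyclic alkenylaluminate 26 (not isolated)
Conditions: Red-Al, THF, 0 °C→rt; EtOAc; I2, −78→0 °C; aq. Na2S2O3
Reagents that add atoms: iodine II
Why: Alkoxide-directed trans-hydroalumination delivers hydride to C7 and aluminium to C8 in a five-membered chelate, and iodinolysis with retention should give the Z iodide with iodine cis to C6.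

Step 18
Reactants: 27 (S,Z)-5-[(tert-butyldimethylsilyl)oxy]-3-iodo-4-methylpent-2-en-1-ol
Product: 28 (S,Z)-5-[(tert-butyldimethylsilyl)oxy]-3-iodo-4-methylpent-2-enal
Conditions: MnO2, CH2Cl2, rt, dark
Reagents that add atoms: none
Why: MnO2 oxidation of the allylic alcohol under neutral conditions should keep the Z geometry of the β-iodo enal.

Step 19
Reactants: 28 (S,Z)-5-[(tert-butyldimethylsilyl)oxy]-3-iodo-4-methylpent-2-enal; 29 (trimethylsilyl)acetylene
Product: 31 (4Z,6S)-7-[(tert-butyldimethylsilyl)oxy]-5-iodo-6-methyl-1-(trimethylsilyl)hept-4-en-1-yn-3-ol (both C3 epimers), via lithium acetylide 30 (not isolated)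
Conditions: n-BuLi, THF, −78 °C; then 28; H2O
Reagents that add atoms: none
Why: 1,2-Addition of the lithium acetylide at −78 °C should outrun addition–elimination at the β-iodo enal; the C6 epimers converge in step 20.

Step 20
Reactants: 31 (4Z,6S)-7-[(tert-butyldimethylsilyl)oxy]-5-iodo-6-methyl-1-(trimethylsilyl)hept-4-en-1-yn-3-ol
Product: 32 (S,Z)-7-[(tert-butyldimethylsilyl)oxy]-5-iodo-6-methyl-1-(trimethylsilyl)hept-4-en-1-yn-3-one
Conditions: MnO2, CH2Cl2, rt
Reagents that add atoms: none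
Why: MnO2 oxidation of the doubly activated carbinol gives the ynone needed for a reagent-controlled reduction.

Step 21
Reactants: 32 (S,Z)-7-[(tert-butyldimethylsilyl)oxy]-5-iodo-6-methyl-1-(trimethylsilyl)hept-4-en-1-yn-3-one
Product: 33 (3S,4Z,6S)-7-[(tert-butyldimethylsilyl)oxy]-5-iodo-6-methyl-1-(trimethylsilyl)hept-4-en-1-yn-3-ol
Conditions: (S)-Alpine-Borane (neat), rt; MeCHO; ethanolamine
Reagents that add atoms: none
Why: Midland reduction with the enantiomeric reagent (from (−)-α-pinene), alkynyl again in the small-group position, should set the C6 carbinol, which later directs the dihydroxylation and is inverted to the chloride.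

Step 22
Reactants: 33 (3S,4Z,6S)-7-[(tert-butyldimethylsilyl)oxy]-5-iodo-6-methyl-1-(trimethylsilyl)hept-4-en-1-yn-3-ol
Product: 34 (3S,4Z,6S)-3,7-bis[(tert-butyldimethylsilyl)oxy]-5-iodo-6-methyl-1-(trimethylsilyl)hept-4-en-1-yne
Conditions: TBSOTf, 2,6-lutidine, CH2Cl2, −78 °C
Reagents that add atoms: tert-butyldimethylsilyl triflate CC(C)(C)[Si](C)(C)OS(=O)(=O)C(F)(F)F
Why: A silyl triflate with a hindered base protects the secondary allylic-propargylic alcohol without ionising it.

Step 23
Reactants: 34 (3S,4Z,6S)-3,7-bis[(tert-butyldimethylsilyl)oxy]-5-iodo-6-methyl-1-(trimethylsilyl)hept-4-en-1-yne; 19 trans-fused lactone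
Product: 36 hydroxy enone (C9 ketone, free 2-OH, C7=C8 with C6 cis to C9, 6-OTBS, 19-OTBS, C16–SiMe3, C4–TIPS, 12-OPMB), via vinyllithium 35 (not isolated)
Conditions: t-BuLi (2 equiv), Et2O, −78 °C; then 19, THF, −78 °C; AcOH, −78 °C
Reagents that add atoms: none
Why: Iodine–lithium exchange with retention gives the Z vinyllithium, whose addition to the strained lactone carbonyl (nucleophilic acyl substitution) should stop at the lithium hemiketal at −78 °C and release the C9 ketone and the C2 hydroxyl on work-up.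

Step 24
Reactants: 36 hydroxy enone
Product: 38 (9S)-2,9-diol with terminal C5≡C16 alkyne, via TMS-alkyne diol 37 (not isolated)
Conditions: NaBH4, CeCl3·7H2O, MeOH, −78→0 °C; then K2CO3, rt
Reagents that add atoms: none
Why: Luche 1,2-reduction should follow the Felkin–Anh model, hydride entering anti to the quaternary C1 substituent of C10 to give the 9S alcohol, and the carbonate, added only after the ketone is consumed, cleaves the alkynyl C–SiMe3 bond alone.

Step 25
Reactants: 38 (9S)-2,9-diol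
Product: 39 2,9-diacetate
Conditions: Ac2O, pyridine, DMAP (cat.), CH2Cl2, rt
Reagents that add atoms: acetic anhydride CC(=O)OC(C)=O
Why: DMAP-catalysed acetylation installs the two acetates of the target on the only free hydroxyls, at C2 and C9.

Step 26
Reactants: 39 2,9-diacetate
Product: 40 6,19-diol (2,9-diacetate)
Conditions: HF·pyridine, pyridine, THF, 0 °C→rt
Reagents that add atoms: none
Why: Buffered HF·pyridine cleaves both O–Si bonds but neither the alkynyl C–Si bond nor the acetates.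

Step 27
Reactants: 40 6,19-diol
Product: 42 6,7,8,19-tetraol (C7 and C8 as in the target), via osmate ester 41 (not isolated)
Conditions: OsO4 (1.1 equiv), TMEDA, CH2Cl2, −78 °C; then aq. Na2SO3, THF, rt
Reagents that add atoms: osmium tetroxide O=[Os](=O)(=O)=O
Why: Hydrogen-bond-directed dihydroxylation by OsO4·TMEDA: with H6 and H9 eclipsing the alkene (A1,3 strain across the cis C6/C9 pair) the C6 hydroxyl and the C9 acetoxy group lie on one face and the bulky C10 residue on the other, so syn addition on the hydroxyl face should set C7 and C8 as in the target.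

Step 28
Reactants: 42 6,7,8,19-tetraol
Product: 44 hydroxy lactone (C19–O7 γ-lactone, 8-OH, 6-OH, terminal C5≡C16 alkyne), via seco acid 43 (not isolated)
Conditions: TEMPO (cat.), NaOCl (cat.), NaClO2, MeCN/pH 6.7 phosphate buffer, 35 °C; then PPTS, CH2Cl2, rt
Reagents that add atoms: sodium chlorite [Na+].[O-]Cl=O
Why: TEMPO/chlorite oxidation is selective for the primary alcohol, and the acid should close to the γ-lactone on O7, favoured over the δ-lactone on O6, while O9 is blocked as its acetate.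

Step 29
Reactants: 44 hydroxy lactone
Product: 46 2-iodoalkene (C5(I)=C16H2), via C5 stannane 45 (not isolated)
Conditions: Bu3SnH, Mo(CO)3(CNt-Bu)3 (cat.), hydroquinone, THF, 55 °C; then I2, CH2Cl2, 0 °C
Reagents that add atoms: iodine II
Why: Molybdenum-catalysed hydrostannation of propargylic alcohols places tin on the internal carbon (C5), and iododestannylation with retention gives the 2-iodoalkene; the hindered TIPS-alkyne should not react.

Step 30
Reactants: 46 2-iodoalkene
Product: 47 terminal C3≡C4 alkyne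
Conditions: TBAF, AcOH, THF, 0 °C→rt
Reagents that add atoms: none
Why: Fluoride cleaves the alkynyl C–Si bond, and buffering with acetic acid protects the acetates and the β-hydroxy lactone.

Step 31
Reactants: 47 terminal C3≡C4 alkyne
Product: 50 (3Z)-C4 vinylstannane, via alkynylstannane 48 (not isolated), via stannyl zirconocene 49 (not isolated)
Conditions: Bu3SnOMe, ZnBr2 (cat.), THF, rt, then evaporation; Cp2Zr(H)Cl (excess), THF, rt; H2O
Reagents that add atoms: tributyltin methoxide CCCC[Sn](CCCC)(CCCC)OC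
Why: Zinc-catalysed stannylation of the terminal alkyne followed by syn hydrozirconation (Schwartz reagent, zirconium on the tin-bearing carbon) and protonolysis with retention should give the Z vinylstannane.

Step 32
Reactants: 50 (3Z)-C4 vinylstannane
Product: 51 macrocyclic 6-alcohol (ten-membered ring, 3Z,5(16)-diene, 12-OPMB)
Conditions: Pd(PPh3)4 (cat.), CuTC, DMF, rt, slow addition to 1 mM
Reagents that add atoms: none
Why: Copper-assisted intramolecular Stille coupling joins C4 to C5 with retention at both alkenyl carbons and should close the ten-membered ring under high dilution.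

Step 33
Reactants: 51 macrocyclic 6-alcohol
Product: 52 (6S)-chloride (12-OPMB)
Conditions: PPh3, hexachloroacetone, CH2Cl2, −20→0 °C
Reagents that add atoms: hexachloroacetone O=C(C(Cl)(Cl)Cl)C(Cl)(Cl)Cl
Why: Phosphine/hexachloroacetone chlorination (Appel type) is an SN2 displacement of the alkoxyphosphonium ion, known for secondary allylic alcohols to proceed with inversion and little allylic transposition, and the tertiary C8 hydroxyl should not react.

Step 34
Reactants: 52 (6S)-chloride
Product: 53 12-alcohol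
Conditions: DDQ, CH2Cl2/pH 7 buffer, 0 °C
Reagents that add atoms: none
Why: DDQ oxidises only the electron-rich PMB ether to its oxocarbenium ion, which water cleaves to the C12 alcohol.

Step 35
Reactants: 53 12-alcohol
Product: 54 CNP0305105.1
Conditions: (EtCO)2O, pyridine, DMAP (cat.), CH2Cl2, 0 °C
Reagents that add atoms: propionic anhydride CCC(=O)OC(=O)CC
Why: DMAP-catalysed acylation esterifies the secondary C12 alcohol, and the hindered tertiary C8 hydroxyl should stay free.

Compound list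
1 | prop-2-yn-1-ol | C#CCO | starting material
2 | (E)-[3-(dimethylalumanyloxy)-2-methylprop-1-enyl]dimethylalane | C[Al](C)OC/C(C)=C/[Al](C)C | intermediate
3 | (E)-3-iodo-2-methylprop-2-en-1-ol | OC/C(C)=C/I | intermediate
4 | (E)-3-iodo-2-methylprop-2-enal | O=C/C(C)=C/I | intermediate
5 | (triisopropylsilyl)acetylene | C#C[Si](C(C)C)(C(C)C)C(C)C | starting material
6 | lithium (triisopropylsilyl)acetylide | [Li]C#C[Si](C(C)C)(C(C)C)C(C)C | intermediate
7 | rac-(E)-1-iodo-2-methyl-5-(triisopropylsilyl)pent-1-en-4-yn-3-ol | CC(C)[Si](C(C)C)(C(C)C)C#CC(O)/C(C)=C/I | intermediate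
8 | (E)-1-iodo-2-methyl-5-(triisopropylsilyl)pent-1-en-4-yn-3-one | CC(C)[Si](C(C)C)(C(C)C)C#CC(=O)/C(C)=C/I | intermediate
9 | (S,E)-1-iodo-2-methyl-5-(triisopropylsilyl)pent-1-en-4-yn-3-ol | CC(C)[Si](C(C)C)(C(C)C)C#C[C@H](O)/C(C)=C/I | intermediate
10 | 4-methoxybenzyl alcohol | COc1ccc(CO)cc1 | starting material
11 | (E)-1,2-dichlorovinyl 4-methoxybenzyl ether | COc1ccc(CO/C(Cl)=C\Cl)cc1 | intermediate
12 | lithium [(4-methoxybenzyl)oxy]acetylide | [Li]C#COCc1ccc(OC)cc1 | intermediate
13 | ethynyl 4-methoxybenzyl ether | C#COCc1ccc(OC)cc1 | intermediate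
14 | (E)-2-{2-[(4-methoxybenzyl)oxy]vinyl}-4,4,5,5-tetramethyl-1,3,2-dioxaborolane | COc1ccc(CO/C=C/B2OC(C)(C)C(C)(C)O2)cc1 | intermediate
15 | (3R,4E,6E)-7-[(4-methoxybenzyl)oxy]-4-methyl-1-(triisopropylsilyl)hepta-4,6-dien-1-yn-3-ol | CC(C)[Si](C(C)C)(C(C)C)C#C[C@H](O)/C(C)=C/C=C/OCc1ccc(OC)cc1 | intermediate
16 | but-2-ynoic acid | CC#CC(=O)O | starting material
17 | but-2-ynoate ester of 15 | CC(C)[Si](C(C)C)(C(C)C)C#C[C@H](OC(=O)C#CC)/C(C)=C/C=C/OCc1ccc(OC)cc1 | intermediate
18 | (Z)-but-2-enoate ester of 15 (Diels–Alder precursor) | CC(C)[Si](C(C)C)(C(C)C)C#C[C@H](OC(=O)/C=C\C)/C(C)=C/C=C/OCc1ccc(OC)cc1 | intermediate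
19 | (3R,3aS,6R,7R,7aS)-6-[(4-methoxybenzyl)oxy]-3a,7-dimethyl-3-[(triisopropylsilyl)ethynyl]-3a,6,7,7a-tetrahydroisobenzofuran-1(3H)-one (trans-fused lactone) | CC(C)[Si](C(C)C)(C(C)C)C#C[C@H](OC3=O)[C@@]2(C)C=C[C@@H](OCc4ccc(OC)cc4)[C@H](C)[C@@H]23 | intermediate
20 | methyl (S)-3-hydroxy-2-methylpropanoate | COC(=O)[C@@H](C)CO | starting material
21 | methyl (S)-3-[(tert-butyldimethylsilyl)oxy]-2-methylpropanoate | COC(=O)[C@@H](C)CO[Si](C)(C)C(C)(C)C | intermediate
22 | (S)-3-[(tert-butyldimethylsilyl)oxy]-2-methylpropanal | O=C[C@@H](C)CO[Si](C)(C)C(C)(C)C | intermediate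
23 | (R)-tert-butyl[(4,4-dibromo-2-methylbut-3-en-1-yl)oxy]dimethylsilane | BrC(Br)=C[C@@H](C)CO[Si](C)(C)C(C)(C)C | intermediate
24 | lithium (R)-4-[(tert-butyldimethylsilyl)oxy]-3-methylbut-1-ynide | [Li]C#C[C@@H](C)CO[Si](C)(C)C(C)(C)C | intermediate
25 | (R)-5-[(tert-butyldimethylsilyl)oxy]-4-methylpent-2-yn-1-ol | OCC#C[C@@H](C)CO[Si](C)(C)C(C)(C)C | intermediate
26 | sodium cyclic alkenylaluminate (O–Al–C8 chelate, bis(2-methoxyethoxy)) | [Na+].COCCO[Al-]1(OCCOC)OCC=C1[C@@H](C)CO[Si](C)(C)C(C)(C)C | intermediate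
27 | (S,Z)-5-[(tert-butyldimethylsilyl)oxy]-3-iodo-4-methylpent-2-en-1-ol | OC/C=C(\I)[C@@H](C)CO[Si](C)(C)C(C)(C)C | intermediate
28 | (S,Z)-5-[(tert-butyldimethylsilyl)oxy]-3-iodo-4-methylpent-2-enal | O=C/C=C(\I)[C@@H](C)CO[Si](C)(C)C(C)(C)C | intermediate
29 | (trimethylsilyl)acetylene | C#C[Si](C)(C)C | starting material
30 | lithium (trimethylsilyl)acetylide | [Li]C#C[Si](C)(C)C | intermediate
31 | (4Z,6S)-7-[(tert-butyldimethylsilyl)oxy]-5-iodo-6-methyl-1-(trimethylsilyl)hept-4-en-1-yn-3-ol, C3 epimers | C[Si](C)(C)C#CC(O)/C=C(\I)[C@@H](C)CO[Si](C)(C)C(C)(C)C | intermediate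
32 | (S,Z)-7-[(tert-butyldimethylsilyl)oxy]-5-iodo-6-methyl-1-(trimethylsilyl)hept-4-en-1-yn-3-one | C[Si](C)(C)C#CC(=O)/C=C(\I)[C@@H](C)CO[Si](C)(C)C(C)(C)C | intermediate
33 | (3S,4Z,6S)-7-[(tert-butyldimethylsilyl)oxy]-5-iodo-6-methyl-1-(trimethylsilyl)hept-4-en-1-yn-3-ol | C[Si](C)(C)C#C[C@@H](O)/C=C(\I)[C@@H](C)CO[Si](C)(C)C(C)(C)C | intermediate
34 | (3S,4Z,6S)-3,7-bis[(tert-butyldimethylsilyl)oxy]-5-iodo-6-methyl-1-(trimethylsilyl)hept-4-en-1-yne | C[Si](C)(C)C#C[C@@H](O[Si](C)(C)C(C)(C)C)/C=C(\I)[C@@H](C)CO[Si](C)(C)C(C)(C)C | intermediate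
35 | vinyllithium from 34 (Li in place of I, Z retained) | C[Si](C)(C)C#C[C@@H](O[Si](C)(C)C(C)(C)C)/C=C(\[Li])[C@@H](C)CO[Si](C)(C)C(C)(C)C | intermediate
36 | hydroxy enone (C9 ketone, 2-OH, C7=C8 with C6 cis to C9, 6,19-bis-OTBS, C16–SiMe3) | CC(C)[Si](C(C)C)(C(C)C)C#C[C@H](O)[C@@]1(C)C=C[C@@H](OCc2ccc(OC)cc2)[C@H](C)[C@@H]1C(=O)/C(=C\[C@H](O[Si](C)(C)C(C)(C)C)C#C[Si](C)(C)C)[C@@H](C)CO[Si](C)(C)C(C)(C)C | intermediate
37 | (9S)-2,9-diol, C16–SiMe3 retained | CC(C)[Si](C(C)C)(C(C)C)C#C[C@H](O)[C@@]1(C)C=C[C@@H](OCc2ccc(OC)cc2)[C@H](C)[C@@H]1[C@H](O)/C(=C\[C@H](O[Si](C)(C)C(C)(C)C)C#C[Si](C)(C)C)[C@@H](C)CO[Si](C)(C)C(C)(C)C | intermediate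
38 | (9S)-2,9-diol with terminal C5≡C16 alkyne | CC(C)[Si](C(C)C)(C(C)C)C#C[C@H](O)[C@@]1(C)C=C[C@@H](OCc2ccc(OC)cc2)[C@H](C)[C@@H]1[C@H](O)/C(=C\[C@H](O[Si](C)(C)C(C)(C)C)C#C)[C@@H](C)CO[Si](C)(C)C(C)(C)C | intermediate
39 | 2,9-diacetate (6,19-bis-OTBS) | CC(C)[Si](C(C)C)(C(C)C)C#C[C@H](OC(C)=O)[C@@]1(C)C=C[C@@H](OCc2ccc(OC)cc2)[C@H](C)[C@@H]1[C@H](OC(C)=O)/C(=C\[C@H](O[Si](C)(C)C(C)(C)C)C#C)[C@@H](C)CO[Si](C)(C)C(C)(C)C | intermediate
40 | 6,19-diol (2,9-diacetate) | CC(C)[Si](C(C)C)(C(C)C)C#C[C@H](OC(C)=O)[C@@]1(C)C=C[C@@H](OCc2ccc(OC)cc2)[C@H](C)[C@@H]1[C@H](OC(C)=O)/C(=C\[C@H](O)C#C)[C@@H](C)CO | intermediate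
41 | C7/C8 osmate(VI) ester, TMEDA complex | CC(C)[Si](C(C)C)(C(C)C)C#C[C@H](OC(C)=O)[C@@]1(C)C=C[C@@H](OCc2ccc(OC)cc2)[C@H](C)[C@@H]1[C@H](OC(C)=O)[C@]3(O[Os-2]4(=O)(=O)([N+](C)(C)CC[N+]4(C)C)O[C@H]3[C@H](O)C#C)[C@@H](C)CO | intermediate
42 | 6,7,8,19-tetraol (2,9-diacetate) | CC(C)[Si](C(C)C)(C(C)C)C#C[C@H](OC(C)=O)[C@@]1(C)C=C[C@@H](OCc2ccc(OC)cc2)[C@H](C)[C@@H]1[C@H](OC(C)=O)[C@@](O)([C@@H](O)[C@H](O)C#C)[C@@H](C)CO | intermediate
43 | seco acid (C19 carboxylic acid, 6,7,8-triol) | CC(C)[Si](C(C)C)(C(C)C)C#C[C@H](OC(C)=O)[C@@]1(C)C=C[C@@H](OCc2ccc(OC)cc2)[C@H](C)[C@@H]1[C@H](OC(C)=O)[C@@](O)([C@@H](O)[C@H](O)C#C)[C@@H](C)C(=O)O | intermediate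
44 | hydroxy lactone (C19–O7 γ-lactone, 8-OH, 6-OH, terminal C5≡C16 alkyne) | CC(C)[Si](C(C)C)(C(C)C)C#C[C@H](OC(C)=O)[C@@]1(C)C=C[C@@H](OCc2ccc(OC)cc2)[C@H](C)[C@@H]1[C@H](OC(C)=O)[C@]3(O)[C@@H](C)C(=O)O[C@H]3[C@H](O)C#C | intermediate
45 | C5 tributylstannane (2-stannylalkene) | CC(C)[Si](C(C)C)(C(C)C)C#C[C@H](OC(C)=O)[C@@]1(C)C=C[C@@H](OCc2ccc(OC)cc2)[C@H](C)[C@@H]1[C@H](OC(C)=O)[C@]3(O)[C@@H](C)C(=O)O[C@H]3[C@H](O)C(=C)[Sn](CCCC)(CCCC)CCCC | intermediate
46 | 2-iodoalkene (C5(I)=C16H2), C4–TIPS | CC(C)[Si](C(C)C)(C(C)C)C#C[C@H](OC(C)=O)[C@@]1(C)C=C[C@@H](OCc2ccc(OC)cc2)[C@H](C)[C@@H]1[C@H](OC(C)=O)[C@]3(O)[C@@H](C)C(=O)O[C@H]3[C@H](O)C(I)=C | intermediate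
47 | terminal C3≡C4 alkyne with C5 iodide | C#C[C@H](OC(C)=O)[C@@]1(C)C=C[C@@H](OCc2ccc(OC)cc2)[C@H](C)[C@@H]1[C@H](OC(C)=O)[C@]3(O)[C@@H](C)C(=O)O[C@H]3[C@H](O)C(I)=C | intermediate
48 | C4 alkynylstannane | CCCC[Sn](CCCC)(CCCC)C#C[C@H](OC(C)=O)[C@@]1(C)C=C[C@@H](OCc2ccc(OC)cc2)[C@H](C)[C@@H]1[C@H](OC(C)=O)[C@]3(O)[C@@H](C)C(=O)O[C@H]3[C@H](O)C(I)=C | intermediate
49 | C4 stannyl zirconocene (1,1-dimetallated alkene) | CCCC[Sn](CCCC)(CCCC)/C(=C\[C@H](OC(C)=O)[C@@]1(C)C=C[C@@H](OCc2ccc(OC)cc2)[C@H](C)[C@@H]1[C@H](OC(C)=O)[C@]3(O)[C@@H](C)C(=O)O[C@H]3[C@H](O)C(I)=C)[Zr](Cl)(C4C=CC=C4)C5C=CC=C5 | intermediate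
50 | (3Z)-C4 vinylstannane with C5 iodide | CCCC[Sn](CCCC)(CCCC)/C=C\[C@H](OC(C)=O)[C@@]1(C)C=C[C@@H](OCc2ccc(OC)cc2)[C@H](C)[C@@H]1[C@H](OC(C)=O)[C@]3(O)[C@@H](C)C(=O)O[C@H]3[C@H](O)C(I)=C | intermediate
51 | macrocyclic 6-alcohol (3Z,5(16)-diene, 12-OPMB) | C=C1/C=C\[C@H](OC(C)=O)[C@@]2(C)C=C[C@@H](OCc3ccc(OC)cc3)[C@H](C)[C@@H]2[C@H](OC(C)=O)[C@]2(O)[C@@H](C)C(=O)O[C@H]2[C@@H]1O | intermediate
52 | (6S)-chloride, 12-OPMB | C=C1/C=C\[C@H](OC(C)=O)[C@@]2(C)C=C[C@@H](OCc3ccc(OC)cc3)[C@H](C)[C@@H]2[C@H](OC(C)=O)[C@]2(O)[C@@H](C)C(=O)O[C@H]2[C@H]1Cl | intermediate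
53 | 12-alcohol (12-O-despropionyl target) | C=C1/C=C\[C@H](OC(C)=O)[C@@]2(C)C=C[C@@H](O)[C@H](C)[C@@H]2[C@H](OC(C)=O)[C@]2(O)[C@@H](C)C(=O)O[C@H]2[C@H]1Cl | intermediate
54 | CNP0305105.1 | C=C1/C=C\[C@H](OC(C)=O)[C@@]2(C)C=C[C@@H](OC(=O)CC)[C@H](C)[C@@H]2[C@H](OC(C)=O)[C@]2(O)[C@@H](C)C(=O)O[C@H]2[C@H]1Cl | target

Total step count: 35 steps.
Longest linear sequence: 23 steps (steps 13–35, from the (S)-Roche ester 20); the diene line (steps 1–5, 9–12, then 23–35) has 22.

Steps most likely to fail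

1. Step 12 (intramolecular Diels–Alder reaction). The cycloaddition may be too slow, because the inside C15 methyl disfavours the s-cis diene and the tether imposes the electronically mismatched orientation. The allylic-propargylic ester may ionise or undergo acyloxy migration at the temperature needed. Endo closure to the cis-fused lactone may compete. The fallback sets out from 15 and returns at 19. Dienol 15 would be esterified with propiolic acid (DCC, CH2Cl2, −20 °C) to the propiolate ester F1. This more reactive alkynoate dienophile has no endo/exo question and should cyclise at 80–110 °C in toluene to the cyclohexa-1,4-diene-fused butenolide F2, with C1 and C12 set as in the main route. Conjugate addition of Me2CuLi (Et2O, −78 °C) anti to the C12 ether would then introduce C20. Protonation of the lactone enolate from the face opposite the C15 and C20 methyl groups should give the trans-fused lactone 19.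

2. Step 32 (Stille ring closure). Reductive elimination to the strained ten-membered diene may be slower than protodestannylation, oligomerisation or ionisation of the allylic acetate at C2. The fallback sets out from 47 and returns at 51. The terminal alkyne and the 2-iodoalkene of 47 would be joined directly by intramolecular Sonogashira coupling (Pd(PPh3)4, CuI, i-Pr2NH, THF, high dilution) to the ten-membered cyclic enyne F3. Semireduction of the ring alkyne with Zn(Cu/Ag) in MeOH/H2O would then give the 3Z alkene of 51.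

3. Step 23 (fragment union at C9). The hindered trisubstituted vinyllithium may deprotonate C10 of the lactone, which returns or epimerises 19, or may add sluggishly to the crowded carbonyl. The fallback sets out from 19 and returns at 36. Lactone 19 would be opened with MeNH(OMe)·HCl/Me3Al (CH2Cl2, 0 °C) to the hydroxy Weinreb amide F4 and capped at O2 (TMSCl, imidazole) as the trimethylsilyl ether F5. Addition of vinyllithium 35 to this open-chain, more accessible acyl donor gives a chelated tetrahedral intermediate that cannot over-add. Work-up with citric acid in MeOH releases the ketone and removes the silyl group to give 36.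

Further compounds
F1 | step 12 | propiolate ester of 15 | CC(C)[Si](C(C)C)(C(C)C)C#C[C@H](OC(=O)C#C)/C(C)=C/C=C/OCc1ccc(OC)cc1
F2 | step 12 | cyclohexa-1,4-diene-fused butenolide (C10=C11, no C20) | CC(C)[Si](C(C)C)(C(C)C)C#C[C@H](OC3=O)[C@@]2(C)C=C[C@@H](OCc4ccc(OC)cc4)C=C23
F3 | step 32 | ten-membered cyclic enyne (C3≡C4, C5=C16H2, 6-OH) | C=C1C#C[C@H](OC(C)=O)[C@@]2(C)C=C[C@@H](OCc3ccc(OC)cc3)[C@H](C)[C@@H]2[C@H](OC(C)=O)[C@]2(O)[C@@H](C)C(=O)O[C@H]2[C@@H]1O
F4 | step 23 | hydroxy Weinreb amide from 19 | CC(C)[Si](C(C)C)(C(C)C)C#C[C@H](O)[C@@]1(C)C=C[C@@H](OCc2ccc(OC)cc2)[C@H](C)[C@@H]1C(=O)N(C)OC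
F5 | step 23 | O2-trimethylsilyl ether of F4 | CC(C)[Si](C(C)C)(C(C)C)C#C[C@H](O[Si](C)(C)C)[C@@]1(C)C=C[C@@H](OCc2ccc(OC)cc2)[C@H](C)[C@@H]1C(=O)N(C)OC
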